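The three bonds that meet around the ether methylene are cut: O7–C9', C9'–C8' and the lactone O–C7' bond. C9' has only C8' and the tetrahydrofuran oxygen as neighbours, so it can come from formaldehyde. C8' and C7' bear a new carbon and a new oxygen on opposite faces, which is the signature of an E-styrene. One cationic cascade thus closes both rings of the cis-fused tetrahydrofuran/γ-lactone core and sets C8' and C7'. Its precursor is the (2S,3S) syn-aldol acid with the C7 hydroxyl, the C9 carboxyl and an (E)-2-arylvinyl group on C8, the guaiacyl phenol masked as an electron-poor tosylate and the syringyl phenol as a benzyl ether.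

Key step: step 7

Remarks: lignan numbering is used (guaiacyl unit C7–C8–C9, C9 = lactone carbonyl; syringyl unit C7'–C8'–C9', C9' = ether methylene). The target is (7S,8S,8'R,7'S), i.e. (3S,3aR,6S,6aS) in furo[3,4-c]furanone numbering, with both aryl groups exo on the cis-fused bicycle. Assumption: paraformaldehyde is drawn as monomeric formaldehyde. The (S)-4-benzyl auxiliary is the enantiomer that gives the (2S,3S) aldol.

Step 1
Reactants: 1 syringaldehyde
Product: 2 4-(benzyloxy)-3,5-dimethoxybenzaldehyde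
Conditions: BnBr (1.2 equiv), K2CO3 (2 equiv), DMF, 60 °C
Reagents that add atoms: benzyl bromide, BrCc1ccccc1
Why: Williamson ether synthesis, in which the phenoxide displaces bromide from benzyl bromide (SN2); the two flanking methoxy groups slow but do not block O-alkylation at 60 °C, and no stereocentre is involved.

Step 2
Reactants: 2 4-(benzyloxy)-3,5-dimethoxybenzaldehyde; 3 (2-carboxyethyl)triphenylphosphonium bromide
Product: 5 (E)-4-[4-(benzyloxy)-3,5-dimethoxyphenyl]but-3-enoic acid, via ylide carboxylate 4 (not isolated)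
Conditions: 3, NaHMDS (2.2 equiv), THF, 0 °C; then 2, −78 °C → rt; 1 M HCl; crystallisation
Reagents that add atoms: none
Why: Wittig reaction of a carboxylate-bearing ylide (one equivalent of base is taken by the acid), which with aromatic aldehydes should give mainly the E alkene, the minor Z isomer being removed by crystallisation; the double bond stays β,γ because the product remains a carboxylate until acidification.

Step 3
Reactants: 5 (E)-4-[4-(benzyloxy)-3,5-dimethoxyphenyl]but-3-enoic acid; 6 (S)-4-benzyl-1,3-oxazolidin-2-one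
Product: 9 (S)-4-benzyl-3-{(E)-4-[4-(benzyloxy)-3,5-dimethoxyphenyl]but-3-enoyl}oxazolidin-2-one, via mixed pivalic anhydride 7 (not isolated), via lithiated oxazolidinone 8 (not isolated)
Conditions: 5, PivCl, Et3N, THF, −20 °C; 6, n-BuLi, THF, −78 °C; combine, −78 → 0 °C
Reagents that add atoms: none
Why: N-acylation of the lithium oxazolidinide by a mixed pivalic anhydride, which is attacked at the less hindered carbonyl; the low temperature and short base contact should keep the β,γ-double bond from moving into conjugation.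

Step 4
Reactants: 10 vanillin
Product: 11 4-formyl-2-methoxyphenyl 4-methylbenzenesulfonate (O-tosylvanillin)
Conditions: TsCl (1.1 equiv), Et3N (1.5 equiv), DMAP (5 mol%), CH2Cl2, 0 °C → rt
Reagents that add atoms: p-toluenesulfonyl chloride, Cc1ccc(cc1)S(Cl)(=O)=O
Why: Sulfonylation of a phenol under amine base with DMAP catalysis; the aldehyde is inert, and the sulfonate makes the ring electron-poor for the later cationic step.

Step 5
Reactants: 9 (S)-4-benzyl-3-{(E)-4-[4-(benzyloxy)-3,5-dimethoxyphenyl]but-3-enoyl}oxazolidin-2-one; 11 4-formyl-2-methoxyphenyl 4-methylbenzenesulfonate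
Product: 14 (S)-4-benzyl-3-{(2S,3S)-2-[(E)-2-(4-benzyloxy-3,5-dimethoxyphenyl)ethenyl]-3-hydroxy-3-[3-methoxy-4-(tosyloxy)phenyl]propanoyl}oxazolidin-2-one, via boron dienolate 12 (not isolated), via boron aldolate 13 (not isolated)
Conditions: Bu2BOTf (1.2 equiv), i-Pr2NEt (1.4 equiv), CH2Cl2, −78 → 0 °C; 11, −78 → 0 °C; pH 7 buffer, MeOH, 30% H2O2, 0 °C
Reagents that add atoms: none
Why: Evans boron aldol reaction, in which the (Z)-boron dienolate reacts at Cα through a closed Zimmerman–Traxler chair (syn C7/C8) on the face opposite the benzyl group of the (S)-auxiliary in its dipole-minimised conformation, giving the (2S,3S) adduct; α-attack rather than γ-attack follows from the cyclic boron transition state, as in the known aldol reactions of crotonyl imides.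

Step 6
Reactants: 14 (S)-4-benzyl-3-{(2S,3S)-2-[(E)-2-(4-benzyloxy-3,5-dimethoxyphenyl)ethenyl]-3-hydroxy-3-[3-methoxy-4-(tosyloxy)phenyl]propanoyl}oxazolidin-2-one
Product: 16 (2S,3S)-2-[(E)-2-(4-benzyloxy-3,5-dimethoxyphenyl)ethenyl]-3-hydroxy-3-[3-methoxy-4-(tosyloxy)phenyl]propanoic acid, via lithium percarboxylate 15 (not isolated)
Conditions: LiOH (2 equiv), 30% H2O2 (4 equiv), THF/H2O 3:1, 0 °C; aq. Na2SO3; 1 M HCl to pH 2–3, 0 °C
Reagents that add atoms: hydrogen peroxide, OO
Why: Evans hydroperoxide cleavage of the imide, in which the hydroperoxide anion attacks the exocyclic carbonyl and sulfite reduces the percarboxylate before acidification so that no peracid meets the styrene; 0 °C and a short reaction time should avoid retro-aldol cleavage, epimerisation at C8 and attack on the aryl sulfonate, leaving C7 and C8 unchanged.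

Step 7
Reactants: 16 (2S,3S)-2-[(E)-2-(4-benzyloxy-3,5-dimethoxyphenyl)ethenyl]-3-hydroxy-3-[3-methoxy-4-(tosyloxy)phenyl]propanoic acid; 17 paraformaldehyde
Product: 22 (3S,3aR,6S,6aS)-3-[4-(benzyloxy)-3,5-dimethoxyphenyl]-6-[3-methoxy-4-(tosyloxy)phenyl]tetrahydro-1H,3H-furo[3,4-c]furan-1-one, via bis-silyl derivative 18 (not isolated), via oxocarbenium ion 19 (not isolated), via dioxanone 20 (not isolated), via benzylic cation 21 (not isolated)
Conditions: HMDS (1.5 equiv), CH2Cl2, 40 °C, then evaporation; (CH2O)n (1.5 equiv), TMSOTf (0.3 equiv), CH2Cl2, −40 → 20 °C; Et3N, aq. NaHCO3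
Reagents that add atoms: none
Why: Proposed new method: after silylation, TMSOTf condenses the C7 silyl ether with formaldehyde to the oxocarbenium ion O7=C9'H2(+), which may park reversibly on the ester oxygen as the 1,3-dioxan-4-one but is drained when the styrene attacks through C8' (C9'–C8' bond), putting the charge on the benzylic C7', where the silyl ester oxygen closes the lactone (O–C7' bond) and releases Me3Si(+) to carry the chain. The closest known reaction type is the silyl-modified oxonia-Prins cyclisation of styrenyl homoallylic alcohols to tetrahydrofurans with external or aromatic trapping of the benzylic cation, together with Lewis-acid ionisation of 1,3-dioxan-4-ones at the acylal C–O bond; internal carboxyl trapping to a fused γ-lactone is the untested extension. The tetrahydrofuran closes 5-exo with respect to the alkene (the C=O(+) unit lies inside the ring), and the γ-lactone closes by oxygen attack on the exocyclic cation, a closure that is 5-endo with respect to the original C8'=C7' bond, as in halolactonisations of 4-arylbut-3-enoic acids. C8' is fixed by the double tether, since the electrophile (on O7) and the nucleophile (on C8) hang on adjacent ring atoms and only a C7' cation cis to C9 can lactonise, whereas a trans cation can only lose H8' and re-enter by reprotonation; C7' follows from anti addition across the E alkene or, if the cation rotates, from closure with the aryl group on the convex face, both giving the exo syringyl group. The selectivities needed are attack at C8' rather than C7' (secured by the aryl group at the alkene terminus, which also disfavours the six-membered Prins and 2-oxonia-Cope paths) and an inert C7–O bond (secured by the tosyloxy group, which makes the guaiacyl ring electron-poor); C7 and C8 are carried through unchanged.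

Step 8
Reactants: 22 (3S,3aR,6S,6aS)-3-[4-(benzyloxy)-3,5-dimethoxyphenyl]-6-[3-methoxy-4-(tosyloxy)phenyl]tetrahydro-1H,3H-furo[3,4-c]furan-1-one
Product: 25 (3S,3aR,6S,6aS)-3-[4-(benzyloxy)-3,5-dimethoxyphenyl]-6-(4-hydroxy-3-methoxyphenyl)tetrahydro-1H,3H-furo[3,4-c]furan-1-one, via dipotassium salt 23 (not isolated), via seco acid 24 (not isolated)
Conditions: KOH (10 equiv), H2O/1,4-dioxane 1:1, 70 °C; then 1 M HCl to pH 2, rt
Reagents that add atoms: none
Why: Alkaline hydrolysis of an aryl sulfonate (hydroxide attack at sulfur, S–O cleavage) with concurrent saponification of the lactone to a carboxylate that cannot enolise, followed by relactonisation of the cis γ-hydroxy acid on acidification by acyl substitution, which retains C7'; the benzyl ether and the tetrahydrofuran are inert.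

Step 9
Reactants: 25 (3S,3aR,6S,6aS)-3-[4-(benzyloxy)-3,5-dimethoxyphenyl]-6-(4-hydroxy-3-methoxyphenyl)tetrahydro-1H,3H-furo[3,4-c]furan-1-one
Product: 26 (3S,3aR,6S,6aS)-3-(4-hydroxy-3,5-dimethoxyphenyl)-6-(4-hydroxy-3-methoxyphenyl)tetrahydro-1H,3H-furo[3,4-c]furan-1-one (target)
Conditions: H2 (1 atm), 10% Pd/C, EtOAc, rt, stopped at consumption of 25
Reagents that add atoms: none
Why: Catalytic hydrogenolysis of an aryl benzyl ether over Pd/C, which at 1 atm in a neutral solvent should be much faster than cleavage of the ring benzylic C–O bonds; no stereocentre is affected.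

Compound list
1 | syringaldehyde (4-hydroxy-3,5-dimethoxybenzaldehyde) | COc1cc(C=O)cc(OC)c1O | starting material
2 | 4-(benzyloxy)-3,5-dimethoxybenzaldehyde | COc1cc(C=O)cc(OC)c1OCc1ccccc1 | intermediate
3 | (2-carboxyethyl)triphenylphosphonium bromide | OC(=O)CC[P+](c1ccccc1)(c1ccccc1)c1ccccc1.[Br-] | starting material
4 | sodium 3-(triphenylphosphoranylidene)propanoate (ylide carboxylate, not isolated) | [Na+].[O-]C(=O)CC=P(c1ccccc1)(c1ccccc1)c1ccccc1 | intermediate
5 | (E)-4-[4-(benzyloxy)-3,5-dimethoxyphenyl]but-3-enoic acid | OC(=O)C/C=C/c1cc(OC)c(OCc2ccccc2)c(OC)c1 | intermediate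
6 | (S)-4-benzyl-1,3-oxazolidin-2-one | O=C1N[C@@H](Cc2ccccc2)CO1 | starting material
7 | mixed anhydride of 5 and pivalic acid (not isolated) | CC(C)(C)C(=O)OC(=O)C/C=C/c1cc(OC)c(OCc2ccccc2)c(OC)c1 | intermediate
8 | lithium salt of 6 (not isolated) | [Li+].O=C1[N-][C@@H](Cc2ccccc2)CO1 | intermediate
9 | (S)-4-benzyl-3-{(E)-4-[4-(benzyloxy)-3,5-dimethoxyphenyl]but-3-enoyl}oxazolidin-2-one | O=C(C/C=C/c1cc(OC)c(OCc2ccccc2)c(OC)c1)N1[C@@H](Cc2ccccc2)COC1=O | intermediate
10 | vanillin (4-hydroxy-3-methoxybenzaldehyde) | COc1cc(C=O)ccc1O | starting material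
11 | 4-formyl-2-methoxyphenyl 4-methylbenzenesulfonate (O-tosylvanillin) | COc1cc(C=O)ccc1OS(=O)(=O)c1ccc(C)cc1 | intermediate
12 | (Z)-dibutylboron dienolate of 9 (not isolated) | CCCCB(CCCC)O/C(=C\C=C\c1cc(OC)c(OCc2ccccc2)c(OC)c1)N1[C@@H](Cc2ccccc2)COC1=O | intermediate
13 | O-dibutylboryl aldolate of 14 (not isolated) | COc1cc([C@@H](OB(CCCC)CCCC)[C@H](/C=C/c2cc(OC)c(OCc3ccccc3)c(OC)c2)C(=O)N2[C@@H](Cc3ccccc3)COC2=O)ccc1OS(=O)(=O)c1ccc(C)cc1 | intermediate
14 | (S)-4-benzyl-3-{(2S,3S)-2-[(E)-2-(4-benzyloxy-3,5-dimethoxyphenyl)ethenyl]-3-hydroxy-3-[3-methoxy-4-(tosyloxy)phenyl]propanoyl}oxazolidin-2-one | COc1cc([C@@H](O)[C@H](/C=C/c2cc(OC)c(OCc3ccccc3)c(OC)c2)C(=O)N2[C@@H](Cc3ccccc3)COC2=O)ccc1OS(=O)(=O)c1ccc(C)cc1 | intermediate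
15 | lithium peroxycarboxylate of 16 (not isolated) | COc1cc([C@@H](O)[C@H](/C=C/c2cc(OC)c(OCc3ccccc3)c(OC)c2)C(=O)O[O-])ccc1OS(=O)(=O)c1ccc(C)cc1.[Li+] | intermediate
16 | (2S,3S)-2-[(E)-2-(4-benzyloxy-3,5-dimethoxyphenyl)ethenyl]-3-hydroxy-3-[3-methoxy-4-(tosyloxy)phenyl]propanoic acid (key-step precursor) | COc1cc([C@@H](O)[C@H](/C=C/c2cc(OC)c(OCc3ccccc3)c(OC)c2)C(=O)O)ccc1OS(=O)(=O)c1ccc(C)cc1 | intermediate
17 | paraformaldehyde (drawn as formaldehyde) | C=O | starting material
18 | trimethylsilyl ester and C7 trimethylsilyl ether of 16 (not isolated) | COc1cc([C@@H](O[Si](C)(C)C)[C@H](/C=C/c2cc(OC)c(OCc3ccccc3)c(OC)c2)C(=O)O[Si](C)(C)C)ccc1OS(=O)(=O)c1ccc(C)cc1 | intermediate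
19 | O7-methylene oxocarbenium ion of the silyl ester (not isolated) | COc1cc([C@@H]([O+]=C)[C@H](/C=C/c2cc(OC)c(OCc3ccccc3)c(OC)c2)C(=O)O[Si](C)(C)C)ccc1OS(=O)(=O)c1ccc(C)cc1 | intermediate
20 | 1,3-dioxan-4-one from 16 and formaldehyde, (5S,6S)-5-[(E)-2-arylethenyl]-6-aryl (reservoir, not isolated) | COc1cc([C@H]2OCOC(=O)[C@H]2/C=C/c2cc(OC)c(OCc3ccccc3)c(OC)c2)ccc1OS(=O)(=O)c1ccc(C)cc1 | intermediate
21 | C7' benzylic cation of the 2,3-trans-3,4-cis tetrahydrofuran silyl ester (not isolated) | COc1cc([C@H]2OC[C@H]([CH+]c3cc(OC)c(OCc4ccccc4)c(OC)c3)[C@@H]2C(=O)O[Si](C)(C)C)ccc1OS(=O)(=O)c1ccc(C)cc1 | intermediate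
22 | (3S,3aR,6S,6aS)-3-[4-(benzyloxy)-3,5-dimethoxyphenyl]-6-[3-methoxy-4-(tosyloxy)phenyl]tetrahydro-1H,3H-furo[3,4-c]furan-1-one (key-step product) | COc1cc([C@H]2OC[C@H]3[C@@H]2C(=O)O[C@@H]3c2cc(OC)c(OCc4ccccc4)c(OC)c2)ccc1OS(=O)(=O)c1ccc(C)cc1 | intermediate
23 | dipotassium phenoxide carboxylate of 24 (not isolated) | COc1cc([C@H]2OC[C@H]([C@H](O)c3cc(OC)c(OCc4ccccc4)c(OC)c3)[C@@H]2C([O-])=O)ccc1[O-].[K+].[K+] | intermediate
24 | (2S,3S,4R)-4-{(S)-[4-(benzyloxy)-3,5-dimethoxyphenyl](hydroxy)methyl}-2-(4-hydroxy-3-methoxyphenyl)tetrahydrofuran-3-carboxylic acid (not isolated) | COc1cc([C@H]2OC[C@H]([C@H](O)c3cc(OC)c(OCc4ccccc4)c(OC)c3)[C@@H]2C(=O)O)ccc1O | intermediate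
25 | (3S,3aR,6S,6aS)-3-[4-(benzyloxy)-3,5-dimethoxyphenyl]-6-(4-hydroxy-3-methoxyphenyl)tetrahydro-1H,3H-furo[3,4-c]furan-1-one | COc1cc([C@H]2OC[C@H]3[C@@H]2C(=O)O[C@@H]3c2cc(OC)c(OCc4ccccc4)c(OC)c2)ccc1O | intermediate
26 | (3S,3aR,6S,6aS)-3-(4-hydroxy-3,5-dimethoxyphenyl)-6-(4-hydroxy-3-methoxyphenyl)tetrahydro-1H,3H-furo[3,4-c]furan-1-one | COc1cc([C@H]2OC[C@H]3[C@@H]2C(=O)O[C@@H]3c2cc(OC)c(O)c(OC)c2)ccc1O | target

Total step count: 9.
Longest linear sequence: 8 steps (1, 2, 3, 5, 6, 7, 8, 9, from syringaldehyde).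

Steps most likely to fail

Step 7. The cascade may fail in four ways:
- The oxocarbenium ion may add to the alkene face that leaves the C7' cation trans to the ester, so that lactonisation is impossible.
- The reservoir acylal may fail to re-ionise.
- Excess formaldehyde may alkylate the electron-rich syringyl ring.
- Adventitious acid may protonate the styrene and close a lactone without uptake of C9'.

Fallback, using only known reaction types, in which C9' enters together with the alkene carbon and the lactone is closed last: set out from aldehyde 2. Stobbe condensation with dimethyl succinate (NaOMe, MeOH, reflux) should give the (E)-half-ester F1, which is coupled to 6 through its pivalic mixed anhydride to give the imide F2. The boron aldol reaction with 11, run as in step 5, should give the syn adduct F3, and LiOH/H2O2 then releases the hydroxy acid F4. PPTS in warm toluene closes the C7 hydroxyl onto the conjugated methyl ester to give the arylidene lactone acid F5, whose ring already holds O7–C9' and C9'–C8'. DIBAL-H at −78 °C reduces the lactone to the lactol F6, and Et3SiH/BF3·OEt2 removes the anomeric hydroxyl to give the arylidene tetrahydrofuran acid F7. Catalytic TfOH in CH2Cl2 at 0 °C then protonates the styrene at C8' and the carboxyl closes on the benzylic C7' (acid-catalysed lactonisation of a γ-aryl β,γ-unsaturated acid). Because the acid sits on the ring, only the cis-fused lactone with the exo aryl group can form, and the route is rejoined at 22.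

Step 5. Enolisation of the aryl-conjugated β,γ-unsaturated imide may lead to γ-attack, loss of alkene geometry, migration of the double bond into conjugation, or eroded facial control. Fallback, in which the styrene is built after the stereocentres: set out from 6, which is acylated with crotonyl chloride (n-BuLi, THF, −78 °C) to the crotonyl imide F8. Deconjugative enolisation with Bu2BOTf/Et3N and addition of 11 should give the α-vinyl syn-aldol F9 in the same (2S,3S) sense. Olefin cross-metathesis of F9 with the styrene F10 (from 2 and Ph3P=CH2), using the Hoveyda–Grubbs second-generation catalyst in CH2Cl2 at 40 °C, should install the E C8'=C7' bond and return to 14.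

Step 9. Once the phenols are free, hydrogenolysis may go on to cleave the benzylic lactone C7'–O bond or the benzylic ether C7–O bond (over-reduction). Fallback without hydrogen and with the order of the deprotections reversed: set out from 22. The benzyl ether is cleaved with BCl3 and pentamethylbenzene in CH2Cl2 at −78 °C, while the guaiacyl ring is still a sulfonate, to give the phenol tosylate F11. Hydroxide detosylation and relactonisation on acidification, as in step 8, should then give 26 directly.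

Further compounds
F1 | step 7 | (E)-4-[4-(benzyloxy)-3,5-dimethoxyphenyl]-3-(methoxycarbonyl)but-3-enoic acid | COC(=O)/C(CC(=O)O)=C/c1cc(OC)c(OCc2ccccc2)c(OC)c1
F2 | step 7 | (S)-4-benzyl-3-{(E)-4-[4-(benzyloxy)-3,5-dimethoxyphenyl]-3-(methoxycarbonyl)but-3-enoyl}oxazolidin-2-one | COC(=O)/C(CC(=O)N1[C@@H](Cc2ccccc2)COC1=O)=C/c1cc(OC)c(OCc2ccccc2)c(OC)c1
F3 | step 7 | (S)-4-benzyl-3-{(2S,3S)-2-[(E)-2-(4-benzyloxy-3,5-dimethoxyphenyl)-1-(methoxycarbonyl)ethenyl]-3-hydroxy-3-[3-methoxy-4-(tosyloxy)phenyl]propanoyl}oxazolidin-2-one | COc1cc([C@@H](O)[C@@H](C(=O)N2[C@@H](Cc3ccccc3)COC2=O)/C(=C\c2cc(OC)c(OCc3ccccc3)c(OC)c2)C(=O)OC)ccc1OS(=O)(=O)c1ccc(C)cc1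
F4 | step 7 | (2S,3S)-2-[(E)-2-(4-benzyloxy-3,5-dimethoxyphenyl)-1-(methoxycarbonyl)ethenyl]-3-hydroxy-3-[3-methoxy-4-(tosyloxy)phenyl]propanoic acid | COc1cc([C@@H](O)[C@@H](C(=O)O)/C(=C\c2cc(OC)c(OCc3ccccc3)c(OC)c2)C(=O)OC)ccc1OS(=O)(=O)c1ccc(C)cc1
F5 | step 7 | (2S,3S,E)-4-[4-(benzyloxy)-3,5-dimethoxybenzylidene]-2-[3-methoxy-4-(tosyloxy)phenyl]-5-oxotetrahydrofuran-3-carboxylic acid | COc1cc([C@H]2OC(=O)/C(=C/c3cc(OC)c(OCc4ccccc4)c(OC)c3)[C@@H]2C(=O)O)ccc1OS(=O)(=O)c1ccc(C)cc1
F6 | step 7 | (2S,3S,E)-4-[4-(benzyloxy)-3,5-dimethoxybenzylidene]-5-hydroxy-2-[3-methoxy-4-(tosyloxy)phenyl]tetrahydrofuran-3-carboxylic acid (anomer mixture) | COc1cc([C@H]2OC(O)/C(=C/c3cc(OC)c(OCc4ccccc4)c(OC)c3)[C@@H]2C(=O)O)ccc1OS(=O)(=O)c1ccc(C)cc1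
F7 | step 7 | (2S,3S,E)-4-[4-(benzyloxy)-3,5-dimethoxybenzylidene]-2-[3-methoxy-4-(tosyloxy)phenyl]tetrahydrofuran-3-carboxylic acid | COc1cc([C@H]2OC/C(=C/c3cc(OC)c(OCc4ccccc4)c(OC)c3)[C@@H]2C(=O)O)ccc1OS(=O)(=O)c1ccc(C)cc1
F8 | step 5 | (S)-4-benzyl-3-[(E)-but-2-enoyl]oxazolidin-2-one | C/C=C/C(=O)N1[C@@H](Cc2ccccc2)COC1=O
F9 | step 5 | (S)-4-benzyl-3-{(2S,3S)-2-ethenyl-3-hydroxy-3-[3-methoxy-4-(tosyloxy)phenyl]propanoyl}oxazolidin-2-one | COc1cc([C@@H](O)[C@H](C=C)C(=O)N2[C@@H](Cc3ccccc3)COC2=O)ccc1OS(=O)(=O)c1ccc(C)cc1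
F10 | step 5 | 2-(benzyloxy)-5-ethenyl-1,3-dimethoxybenzene | C=Cc1cc(OC)c(OCc2ccccc2)c(OC)c1
F11 | step 9 | (3S,3aR,6S,6aS)-3-(4-hydroxy-3,5-dimethoxyphenyl)-6-[3-methoxy-4-(tosyloxy)phenyl]tetrahydro-1H,3H-furo[3,4-c]furan-1-one | COc1cc([C@H]2OC[C@H]3[C@@H]2C(=O)O[C@@H]3c2cc(OC)c(O)c(OC)c2)ccc1OS(=O)(=O)c1ccc(C)cc1
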